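## Retrosynthetic overview

1. The enal comes from a primary allylic alcohol (MnO2). The 4‑hydroxybenzoate is carried from mid‑route as its TBS ether, made in three steps from 4‑bromophenol.
2. The seven‑membered ring is closed last, at the bond between the olefinic CH and the carbon bearing the CH2O unit. This is a Pd‑catalysed coupling of a 2‑bromoalkene with a tethered carbene (from an aldehyde); the allyl‑Pd formed is captured by acetate.
3. The cyclisation precursor comes from anti‑Markovnikov Wacker oxidation of a vinyl group, aroylation of the secondary OH, and i‑Pr addition to a cyclopentanone.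
4. The cyclopentanone with three contiguous stereocentres comes from Cu‑catalysed enantioselective conjugate addition of a 1‑silylvinyl alane to 3‑methylcyclopent‑2‑enone, then an anti‑aldol of the trapped enolate with 3‑bromobut‑3‑enal.
5. Ring order: cyclopentane from the start, cycloheptene in the penultimate step. Three branches converge (arene acid chloride, bromo‑aldehyde, cyclopentane).

Assumption: compounds 1, 6, 8 and 9 are bought; locants in the "Why" lines are those of the name given for the compound concerned.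

## Route

Step 1
Reactants: 1 4-bromophenol
Product: 2 (4-bromophenoxy)(tert-butyl)dimethylsilane
Conditions: TBSCl, imidazole, DMF, 23 °C
Reagents that add atoms: tert-butyldimethylsilyl chloride, CC(C)(C)[Si](C)(C)Cl
Why: Imidazole‑promoted silylation (silyl ether formation) masks the phenol for the lithiation and the later base‑ and Pd‑mediated steps.

Step 2
Reactants: 2 (4-bromophenoxy)(tert-butyl)dimethylsilane
Product: 4 4-(tert-butyldimethylsilyloxy)benzoic acid, via aryllithium 3 (not isolated)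
Conditions: n-BuLi, THF, −78 °C; CO2 (g), −78 → 23 °C; 1 M HCl
Reagents that add atoms: carbon dioxide, O=C=O
Why: Bromine–lithium exchange followed by carboxylation of the aryllithium with CO2 gives the benzoic acid.

Step 3
Reactants: 4 4-(tert-butyldimethylsilyloxy)benzoic acid
Product: 5 4-(tert-butyldimethylsilyloxy)benzoyl chloride
Conditions: (COCl)2, DMF (cat.), CH2Cl2, 0 → 23 °C
Reagents that add atoms: oxalyl chloride, ClC(=O)C(Cl)=O
Why: Acid chloride formation through the Vilsmeier‑type chloroiminium intermediate; the aryl silyl ether tolerates the anhydrous conditions.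

Step 4
Reactants: 6 3-bromobut-3-en-1-ol
Product: 7 3-bromobut-3-enal
Conditions: Dess–Martin periodinane, CH2Cl2, 0 °C; used at once as a cold solution
Reagents that add atoms: none
Why: Dess–Martin oxidation is non‑basic, and the β,γ‑unsaturated aldehyde is not purified, so it has no chance to isomerise into conjugation.

Step 5
Reactants: 8 ethynyltrimethylsilane; 9 3-methylcyclopent-2-en-1-one
Product: 12 trimethyl({(3S)-3-methyl-3-[1-(trimethylsilyl)ethenyl]cyclopent-1-en-1-yl}oxy)silane, via vinylalane 10 (not isolated), via aluminium enolate 11 (not isolated)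
Conditions: i-Bu2AlH, hexanes/THF, 55 °C; then 9, Cu(OTf)2 (5 mol%), chiral sulfonate-bridged NHC·Ag complex (2.5 mol%), THF, −78 → −15 °C; then TMSOTf, −78 → 0 °C
Reagents that add atoms: trimethylsilyl trifluoromethanesulfonate, C[Si](C)(C)OS(=O)(=O)C(F)(F)F
Why: syn‑Hydroalumination puts Al on the silicon‑bearing carbon, the NHC–Cu‑catalysed enantioselective conjugate addition of this alkenylalane sets the quaternary carbon (3S, catalyst control, antipode chosen accordingly), and O‑silylation of the aluminium enolate fixes the enolate regiochemistry.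

Step 6
Reactants: 12 trimethyl({(3S)-3-methyl-3-[1-(trimethylsilyl)ethenyl]cyclopent-1-en-1-yl}oxy)silane; 7 3-bromobut-3-enal
Product: 15 (2S,3S)-2-[(1S)-3-bromo-1-hydroxybut-3-en-1-yl]-3-methyl-3-[1-(trimethylsilyl)ethenyl]cyclopentan-1-one, via lithium enolate 13 (not isolated), via boron enolate 14 (not isolated)
Conditions: MeLi, THF, 0 °C; (c-C6H11)2BCl, −78 °C; 7, −78 °C; then MeOH, pH 7 buffer
Reagents that add atoms: none
Why: MeLi unmasks the regiodefined enolate, transmetalation gives the ring‑(E) boron enolate, and a Zimmerman–Traxler aldol gives the anti adduct; 7 adds to the face of C‑2 opposite the bulky 1‑silylvinyl group, so C‑2 (S) and C‑1′ (S) are set together.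

Step 7
Reactants: 15 (2S,3S)-2-[(1S)-3-bromo-1-hydroxybut-3-en-1-yl]-3-methyl-3-[1-(trimethylsilyl)ethenyl]cyclopentan-1-one
Product: 16 (2S,3R)-2-[(1S)-3-bromo-1-hydroxybut-3-en-1-yl]-3-ethenyl-3-methylcyclopentan-1-one
Conditions: CF3CO2H (5 equiv), CHCl3, 0 °C
Reagents that add atoms: none
Why: Protodesilylation of the vinylsilane by ipso‑protonation to a β‑silyl‑stabilised cation and loss of silicon; brief cold exposure keeps the β‑hydroxy ketone from dehydrating.

Step 8
Reactants: 16 (2S,3R)-2-[(1S)-3-bromo-1-hydroxybut-3-en-1-yl]-3-ethenyl-3-methylcyclopentan-1-one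
Product: 17 (1R,2S,3R)-2-[(1S)-3-bromo-1-hydroxybut-3-en-1-yl]-3-ethenyl-3-methyl-1-(propan-2-yl)cyclopentan-1-ol
Conditions: LaCl3·2LiCl, THF, 0 °C; i-PrMgCl (3 equiv), −78 → −30 °C; aq. NH4Cl
Reagents that add atoms: isopropylmagnesium chloride, CC(C)[Mg]Cl
Why: Lanthanum‑promoted Grignard 1,2‑addition suppresses enolisation and reduction, and the nucleophile enters the ketone face opposite the adjacent C‑2 side chain (whose metal alkoxide sits on that face), giving the tertiary alcohol with OH cis to the side chain (1R).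

Step 9
Reactants: 17 (1R,2S,3R)-2-[(1S)-3-bromo-1-hydroxybut-3-en-1-yl]-3-ethenyl-3-methyl-1-(propan-2-yl)cyclopentan-1-ol; 5 4-(tert-butyldimethylsilyloxy)benzoyl chloride
Product: 18 (1S)-3-bromo-1-[(1S,2R,5R)-2-ethenyl-5-hydroxy-2-methyl-5-(propan-2-yl)cyclopentyl]but-3-en-1-yl 4-(tert-butyldimethylsilyloxy)benzoate
Conditions: Et3N, DMAP (cat.), CH2Cl2, 0 → 23 °C
Reagents that add atoms: none
Why: DMAP‑catalysed acylation takes the secondary alcohol only, because the tertiary alcohol is too hindered to react.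

Step 10
Reactants: 18 (1S)-3-bromo-1-[(1S,2R,5R)-2-ethenyl-5-hydroxy-2-methyl-5-(propan-2-yl)cyclopentyl]but-3-en-1-yl 4-(tert-butyldimethylsilyloxy)benzoate
Product: 19 (1S)-3-bromo-1-[(1S,2R,5R)-2-hydroxy-5-methyl-5-(2-oxoethyl)-2-(propan-2-yl)cyclopentyl]but-3-en-1-yl 4-(tert-butyldimethylsilyloxy)benzoate
Conditions: PdCl2(PhCN)2 (12 mol%), CuCl2·2H2O (12 mol%), AgNO2 (6 mol%), O2 (1 atm), t-BuOH/MeNO2 15:1, 23 °C
Reagents that add atoms: dioxygen, O=O
Why: Aldehyde‑selective (anti‑Markovnikov) nitrite‑modified Wacker oxidation; the quaternary allylic carbon further disfavours Markovnikov attack and the electron‑poor 2‑bromoalkene is left untouched.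

Step 11
Reactants: 19 (1S)-3-bromo-1-[(1S,2R,5R)-2-hydroxy-5-methyl-5-(2-oxoethyl)-2-(propan-2-yl)cyclopentyl]but-3-en-1-yl 4-(tert-butyldimethylsilyloxy)benzoate
Product: 22 (3R,3aS,4S,8aR)-3-hydroxy-6-(hydroxymethyl)-8a-methyl-3-(propan-2-yl)-1,2,3,3a,4,5,8,8a-octahydroazulen-4-yl 4-hydroxybenzoate, via aziridinylimine 20 (not isolated), via allylic acetate 21 (not isolated)
Conditions: 1-amino-trans-2,3-diphenylaziridine, CH2Cl2, 0 °C; then slow addition to Pd2(dba)3 (5 mol%), PPh3 (20 mol%), n-Bu4NOAc (5 equiv), toluene (0.005 M), 100 °C; then K2CO3, MeOH, 23 °C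
Reagents that add atoms: tetrabutylammonium acetate, CCCC[N+](CCCC)(CCCC)CCCC.CC(=O)[O-]
Why: Proposed new method: Pd‑catalysed intramolecular carbenylative cyclisation with acetate capture – Pd(0) inserts into the 2‑bromoalkene, the N‑aziridinylimine 20 thermally releases the tethered diazoalkane (neutral and sulfinate‑free, so no sulfone can trap the allyl‑Pd), the alkenyl‑Pd carbene undergoes 1,2‑alkenyl migration that closes the seven‑membered ring (new C6–C7 bond) and leaves an η3‑allyl‑Pd spanning C7–C6–CH2, and reversible acetate attack funnels this to the primary allylic acetate 21 with the ring‑internal (necessarily cis) trisubstituted olefin, which K2CO3/MeOH then unmasks together with the phenol; the closest known reaction type is the intermolecular Pd‑catalysed three‑component coupling of alkenyl halides, diazo compounds or sulfonylhydrazones and N‑ or C‑nucleophiles through alkenyl‑carbene migratory insertion to allyl‑Pd (carbenylative amination/alkylation), combined with Tsuji–Trost acetate equilibration; no stereocentre is created.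

Step 12
Reactants: 22 (3R,3aS,4S,8aR)-3-hydroxy-6-(hydroxymethyl)-8a-methyl-3-(propan-2-yl)-1,2,3,3a,4,5,8,8a-octahydroazulen-4-yl 4-hydroxybenzoate
Product: 23 (3R,3aS,4S,8aR)-6-formyl-3-hydroxy-8a-methyl-3-(propan-2-yl)-1,2,3,3a,4,5,8,8a-octahydroazulen-4-yl 4-hydroxybenzoate
Conditions: MnO2 (activated, excess), CH2Cl2, 23 °C
Reagents that add atoms: none
Why: MnO2 oxidises only the primary allylic alcohol to the enal; the tertiary alcohol, phenol and ester are inert, and no base is present that could trigger vinylogous elimination of the benzoate.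

## Compound list

1 | 4-bromophenol | Oc1ccc(Br)cc1 | starting material
2 | (4-bromophenoxy)(tert-butyl)dimethylsilane | CC(C)(C)[Si](C)(C)Oc1ccc(Br)cc1 | intermediate
3 | [4-(tert-butyldimethylsilyloxy)phenyl]lithium | [Li]c1ccc(O[Si](C)(C)C(C)(C)C)cc1 | intermediate
4 | 4-(tert-butyldimethylsilyloxy)benzoic acid | CC(C)(C)[Si](C)(C)Oc1ccc(cc1)C(=O)O | intermediate
5 | 4-(tert-butyldimethylsilyloxy)benzoyl chloride | CC(C)(C)[Si](C)(C)Oc1ccc(cc1)C(Cl)=O | intermediate
6 | 3-bromobut-3-en-1-ol | OCCC(Br)=C | starting material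
7 | 3-bromobut-3-enal | O=CCC(Br)=C | intermediate
8 | ethynyltrimethylsilane | C#C[Si](C)(C)C | starting material
9 | 3-methylcyclopent-2-en-1-one | CC1=CC(=O)CC1 | starting material
10 | diisobutyl[1-(trimethylsilyl)ethenyl]alane | C=C([Si](C)(C)C)[Al](CC(C)C)CC(C)C | intermediate
11 | diisobutylaluminium (3S)-3-methyl-3-[1-(trimethylsilyl)ethenyl]cyclopent-1-en-1-olate | CC(C)C[Al](CC(C)C)OC1=C[C@@](C)(C(=C)[Si](C)(C)C)CC1 | intermediate
12 | trimethyl({(3S)-3-methyl-3-[1-(trimethylsilyl)ethenyl]cyclopent-1-en-1-yl}oxy)silane | C[Si](C)(C)OC1=C[C@@](C)(C(=C)[Si](C)(C)C)CC1 | intermediate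
13 | lithium (3S)-3-methyl-3-[1-(trimethylsilyl)ethenyl]cyclopent-1-en-1-olate | [Li]OC1=C[C@@](C)(C(=C)[Si](C)(C)C)CC1 | intermediate
14 | dicyclohexyl({(3S)-3-methyl-3-[1-(trimethylsilyl)ethenyl]cyclopent-1-en-1-yl}oxy)borane | C1CCCCC1B(OC2=C[C@@](C)(C(=C)[Si](C)(C)C)CC2)C3CCCCC3 | intermediate
15 | (2S,3S)-2-[(1S)-3-bromo-1-hydroxybut-3-en-1-yl]-3-methyl-3-[1-(trimethylsilyl)ethenyl]cyclopentan-1-one | O=C1CC[C@](C)(C(=C)[Si](C)(C)C)[C@H]1[C@@H](O)CC(Br)=C | intermediate
16 | (2S,3R)-2-[(1S)-3-bromo-1-hydroxybut-3-en-1-yl]-3-ethenyl-3-methylcyclopentan-1-one | O=C1CC[C@](C)(C=C)[C@H]1[C@@H](O)CC(Br)=C | intermediate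
17 | (1R,2S,3R)-2-[(1S)-3-bromo-1-hydroxybut-3-en-1-yl]-3-ethenyl-3-methyl-1-(propan-2-yl)cyclopentan-1-ol | CC(C)[C@]1(O)CC[C@](C)(C=C)[C@H]1[C@@H](O)CC(Br)=C | intermediate
18 | (1S)-3-bromo-1-[(1S,2R,5R)-2-ethenyl-5-hydroxy-2-methyl-5-(propan-2-yl)cyclopentyl]but-3-en-1-yl 4-(tert-butyldimethylsilyloxy)benzoate | CC(C)[C@]1(O)CC[C@](C)(C=C)[C@H]1[C@@H](OC(=O)c2ccc(O[Si](C)(C)C(C)(C)C)cc2)CC(Br)=C | intermediate
19 | (1S)-3-bromo-1-[(1S,2R,5R)-2-hydroxy-5-methyl-5-(2-oxoethyl)-2-(propan-2-yl)cyclopentyl]but-3-en-1-yl 4-(tert-butyldimethylsilyloxy)benzoate | CC(C)[C@]1(O)CC[C@](C)(CC=O)[C@H]1[C@@H](OC(=O)c2ccc(O[Si](C)(C)C(C)(C)C)cc2)CC(Br)=C | intermediate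
20 | N-(trans-2,3-diphenylaziridin-1-yl)imine of aldehyde 19 (CH=N–N at the former CHO; aziridine from the racemic reagent) | CC(C)[C@]1(O)CC[C@](C)(CC=NN2C(c3ccccc3)C2c4ccccc4)[C@H]1[C@@H](OC(=O)c5ccc(O[Si](C)(C)C(C)(C)C)cc5)CC(Br)=C | intermediate
21 | (3R,3aS,4S,8aR)-6-(acetoxymethyl)-3-hydroxy-8a-methyl-3-(propan-2-yl)-1,2,3,3a,4,5,8,8a-octahydroazulen-4-yl 4-(tert-butyldimethylsilyloxy)benzoate | CC(C)[C@]1(O)CC[C@]2(C)CC=C(COC(C)=O)C[C@H](OC(=O)c3ccc(O[Si](C)(C)C(C)(C)C)cc3)[C@H]21 | intermediate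
22 | (3R,3aS,4S,8aR)-3-hydroxy-6-(hydroxymethyl)-8a-methyl-3-(propan-2-yl)-1,2,3,3a,4,5,8,8a-octahydroazulen-4-yl 4-hydroxybenzoate | CC(C)[C@]1(O)CC[C@]2(C)CC=C(CO)C[C@H](OC(=O)c3ccc(O)cc3)[C@H]21 | intermediate
23 | (3R,3aS,4S,8aR)-6-formyl-3-hydroxy-8a-methyl-3-(propan-2-yl)-1,2,3,3a,4,5,8,8a-octahydroazulen-4-yl 4-hydroxybenzoate (CNP0267880.1) | CC(C)[C@]1(O)CC[C@]2(C)CC=C(C=O)C[C@H](OC(=O)c3ccc(O)cc3)[C@H]21 | target

## Step count and risks

Total step count: 12

Longest linear sequence: 8 (steps 5–12; the path step 4 then steps 6–12 is also 8; steps 1–3 then 9–12 is 7)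

Three steps most likely to fail:

Step 6. Aldehyde 7 can enolise or isomerise, and the anti and π‑facial selectivities may erode. The fallback makes the side chain by allylation instead of aldol; it sets out from 12 and comes back at 17. The lithium enolate from 12 (MeLi, THF) is hydroxymethylated with monomeric formaldehyde at −78 °C, again anti to the silylvinyl group, to give (2S,3S)-2-(hydroxymethyl)-3-methyl-3-[1-(trimethylsilyl)ethenyl]cyclopentan-1-one F1. CF3CO2H in CHCl3 removes the vinylic silicon to give (2S,3R)-3-ethenyl-2-(hydroxymethyl)-3-methylcyclopentan-1-one F2. i‑PrMgCl/LaCl3·2LiCl adds anti to the CH2OH arm to give (1R,2S,3R)-3-ethenyl-2-(hydroxymethyl)-3-methyl-1-(propan-2-yl)cyclopentan-1-ol F3. TEMPO/PhI(OAc)2 oxidises only the primary alcohol to (1R,2R,5R)-2-ethenyl-5-hydroxy-2-methyl-5-(propan-2-yl)cyclopentane-1-carbaldehyde F4. An indium‑mediated Barbier reaction of F4 with 2,3‑dibromopropene in THF/H2O (chelation between the tertiary OH and the aldehyde, 1,3‑anti induction) installs the 2‑bromoallyl carbinol and returns to 17.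

Step 8. The β‑hydroxy ketone can enolise or undergo retro‑aldol, the secondary Grignard can reduce, and chelation may lower the facial selectivity. The fallback uses a protected substrate under steric control; it sets out from 16 and comes back at 17. Silylation (TESOTf, 2,6‑lutidine, −78 °C) gives (2S,3R)-2-[(1S)-3-bromo-1-(triethylsilyloxy)but-3-en-1-yl]-3-ethenyl-3-methylcyclopentan-1-one F5. The non‑basic organocerium reagent from i‑PrMgCl and CeCl3 (THF, −78 °C) adds anti to the now bulky side chain to give (1R,2S,3R)-2-[(1S)-3-bromo-1-(triethylsilyloxy)but-3-en-1-yl]-3-ethenyl-3-methyl-1-(propan-2-yl)cyclopentan-1-ol F6. PPTS in MeOH removes the silyl group and returns to 17.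

Step 11 (the new cyclisation). Likely failure modes are a carbene 1,2‑H shift back to a vinyl group, β‑hydride elimination of the allyl‑Pd to a 1,3‑diene, and oligomerisation. The fallback uses known chemistry; it sets out from 19 and comes back at 22. An intramolecular Nozaki–Hiyama–Kishi reaction (CrCl2, NiCl2 cat., DMSO/THF, high dilution) joins the bromoalkene carbon to the aldehyde and gives (3R,3aS,4S,8aR)-3,7-dihydroxy-8a-methyl-6-methylidene-3-(propan-2-yl)decahydroazulen-4-yl 4-(tert-butyldimethylsilyloxy)benzoate F7 as C‑7 epimers. A rhenium‑catalysed 1,3‑transposition (Ph3SiOReO3, Et2O, 0 °C) moves the hydroxyl to the exocyclic carbon and the olefin into the ring, giving (3R,3aS,4S,8aR)-3-hydroxy-6-(hydroxymethyl)-8a-methyl-3-(propan-2-yl)-1,2,3,3a,4,5,8,8a-octahydroazulen-4-yl 4-(tert-butyldimethylsilyloxy)benzoate F8. K2CO3 in MeOH removes the aryl silyl group and returns to 22.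

Further compounds
F1 | step 6 | (2S,3S)-2-(hydroxymethyl)-3-methyl-3-[1-(trimethylsilyl)ethenyl]cyclopentan-1-one | O=C1CC[C@](C)(C(=C)[Si](C)(C)C)[C@H]1CO
F2 | step 6 | (2S,3R)-3-ethenyl-2-(hydroxymethyl)-3-methylcyclopentan-1-one | O=C1CC[C@](C)(C=C)[C@H]1CO
F3 | step 6 | (1R,2S,3R)-3-ethenyl-2-(hydroxymethyl)-3-methyl-1-(propan-2-yl)cyclopentan-1-ol | CC(C)[C@]1(O)CC[C@](C)(C=C)[C@H]1CO
F4 | step 6 | (1R,2R,5R)-2-ethenyl-5-hydroxy-2-methyl-5-(propan-2-yl)cyclopentane-1-carbaldehyde | CC(C)[C@]1(O)CC[C@](C)(C=C)[C@H]1C=O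
F5 | step 8 | (2S,3R)-2-[(1S)-3-bromo-1-(triethylsilyloxy)but-3-en-1-yl]-3-ethenyl-3-methylcyclopentan-1-one | O=C1CC[C@](C)(C=C)[C@H]1[C@@H](O[Si](CC)(CC)CC)CC(Br)=C
F6 | step 8 | (1R,2S,3R)-2-[(1S)-3-bromo-1-(triethylsilyloxy)but-3-en-1-yl]-3-ethenyl-3-methyl-1-(propan-2-yl)cyclopentan-1-ol | CC(C)[C@]1(O)CC[C@](C)(C=C)[C@H]1[C@@H](O[Si](CC)(CC)CC)CC(Br)=C
F7 | step 11 | (3R,3aS,4S,8aR)-3,7-dihydroxy-8a-methyl-6-methylidene-3-(propan-2-yl)decahydroazulen-4-yl 4-(tert-butyldimethylsilyloxy)benzoate (C-7 epimers) | CC(C)[C@]1(O)CC[C@]2(C)CC(O)C(=C)C[C@H](OC(=O)c3ccc(O[Si](C)(C)C(C)(C)C)cc3)[C@H]21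
F8 | step 11 | (3R,3aS,4S,8aR)-3-hydroxy-6-(hydroxymethyl)-8a-methyl-3-(propan-2-yl)-1,2,3,3a,4,5,8,8a-octahydroazulen-4-yl 4-(tert-butyldimethylsilyloxy)benzoate | CC(C)[C@]1(O)CC[C@]2(C)CC=C(CO)C[C@H](OC(=O)c3ccc(O[Si](C)(C)C(C)(C)C)cc3)[C@H]21
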